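**Retrosynthetic overview**

1. Target 18 ⇐ oxolane alcohol 15 by acetylation, desilylation and oxidation at C6 (no ring change).
2. Oxolane (second ring): 15 ⇐ 14 by transannular 5-exo attack of the C1 tertiary carbinol on C12 of the (11R,12R)-epoxide, itself from Shi epoxidation of the E-C11=C12 olefin of 13.
3. Carbocycle (first ring): 13 ⇐ 12 ⇐ 10 by head-to-tail closure of the C1–C2 bond: the alkynyl C2 of the open chain adds to the C1 isopropyl ketone (serratol-type carbinol); the alkyne then becomes the 2E olefin.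
4. Chain 10 ⇐ (S)-citronellal (C6–C13, C8 centre) + 4-(trimethylsilyl)but-3-yn-2-one (C2–C5) + MeMgBr (C18) + 3-methylbutan-2-one (C14, C1, isopropyl).
5. Ring order: 14-membered carbocycle first, oxolane second.

Assumption: positions are given in cembrane numbering (C1 = ring carbon bearing isopropyl, C2=C3 olefin, C4 carbinol, C6 ketone, C8 methine, C11 acetoxy carbon, C12 ether carbon), and in step 1 whichever ProPhenol antipode gives the 5R aldol is taken.

**Route**

Step 1
Reactants: 1 (S)-citronellal; 2 4-(trimethylsilyl)but-3-yn-2-one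
Product: 3 (5R,7S)-5-hydroxy-7,11-dimethyl-1-(trimethylsilyl)dodec-10-en-1-yn-3-one
Conditions: the appropriate ProPhenol enantiomer (10 mol %), Et2Zn (20 mol %), 4 Å MS, THF, 0 °C, slow addition of 1
Reagents that add atoms: none
Why: Direct catalytic asymmetric aldol of a methyl ynone (dinuclear zinc–ProPhenol type), in which the catalyst sets the new carbinol (cembrane C6, R) while the C8 centre comes unchanged from citronellal.

Step 2
Reactants: 3 (5R,7S)-5-hydroxy-7,11-dimethyl-1-(trimethylsilyl)dodec-10-en-1-yn-3-one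
Product: 4 (3R,5R,7S)-3,7,11-trimethyl-1-(trimethylsilyl)dodec-10-en-1-yne-3,5-diol
Conditions: MeMgBr (3.5 equiv), CH2Cl2/Et2O, −78 °C; aq NH4Cl
Reagents that add atoms: methylmagnesium bromide, C[Mg]Br
Why: Chelation-controlled Grignard 1,2-addition to the magnesium aldolate of the β-hydroxy ynone (1,3-induction through the six-membered chelate, external attack) gives the 1,3-syn diol and so sets C4 as R; the minor C4 epimer is a separable diastereomer.

Step 3
Reactants: 4 (3R,5R,7S)-3,7,11-trimethyl-1-(trimethylsilyl)dodec-10-en-1-yne-3,5-diol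
Product: 5 (3R,5R,7S)-3,5-bis(tert-butyldimethylsilyloxy)-3,7,11-trimethyl-1-(trimethylsilyl)dodec-10-en-1-yne
Conditions: TBSOTf (2.6 equiv), 2,6-lutidine, CH2Cl2, 0 °C to rt
Reagents that add atoms: tert-butyldimethylsilyl trifluoromethanesulfonate, CC(C)(C)[Si](C)(C)OS(=O)(=O)C(F)(F)F
Why: Silyl triflate silylation caps the secondary and the tertiary propargylic hydroxyl in one operation so that both survive the enolate, fluoride, hydride and rhenium steps; no stereocentre is touched.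

Step 4
Reactants: 5 (3R,5R,7S)-3,5-bis(tert-butyldimethylsilyloxy)-3,7,11-trimethyl-1-(trimethylsilyl)dodec-10-en-1-yne
Product: 6 (2E,6S,8R,10R)-8,10-bis(tert-butyldimethylsilyloxy)-2,6,10-trimethyl-12-(trimethylsilyl)dodec-2-en-11-yn-1-ol
Conditions: SeO2 (0.3 equiv), t-BuOOH (3 equiv), salicylic acid (cat.), CH2Cl2, rt
Reagents that add atoms: tert-butyl hydroperoxide, CC(C)(C)OO
Why: Catalytic selenium dioxide allylic oxidation (ene reaction then [2,3]-shift) hydroxylates only the E-methyl of the trisubstituted olefin, which fixes the E geometry of the future C11=C12 bond.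

Step 5
Reactants: 6 (2E,6S,8R,10R)-8,10-bis(tert-butyldimethylsilyloxy)-2,6,10-trimethyl-12-(trimethylsilyl)dodec-2-en-11-yn-1-ol
Product: 7 (2E,6S,8R,10R)-1-bromo-8,10-bis(tert-butyldimethylsilyloxy)-2,6,10-trimethyl-12-(trimethylsilyl)dodec-2-en-11-yne
Conditions: CBr4, PPh3, CH2Cl2, 0 °C
Reagents that add atoms: carbon tetrabromide, BrC(Br)(Br)Br
Why: Appel bromination of the primary allylic alcohol under neutral conditions proceeds without allylic transposition or loss of olefin geometry.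

Step 6
Reactants: 7 (2E,6S,8R,10R)-1-bromo-8,10-bis(tert-butyldimethylsilyloxy)-2,6,10-trimethyl-12-(trimethylsilyl)dodec-2-en-11-yne; 8 3-methylbutan-2-one
Product: 10 (6E,10S,12R,14R)-12,14-bis(tert-butyldimethylsilyloxy)-2,6,10,14-tetramethyl-16-(trimethylsilyl)hexadec-6-en-15-yn-3-one, via lithium 3-methylbut-1-en-2-olate 9 (not isolated)
Conditions: 8 (3 equiv), LDA, THF, −78 °C; then 7, DMPU, −78 to −20 °C
Reagents that add atoms: none
Why: Kinetic deprotonation at the methyl group followed by SN2 alkylation of the lithium enolate with the primary allylic bromide brings in C14, C1 and the isopropyl group as the isopropyl ketone.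

Step 7
Reactants: 10 (6E,10S,12R,14R)-12,14-bis(tert-butyldimethylsilyloxy)-2,6,10,14-tetramethyl-16-(trimethylsilyl)hexadec-6-en-15-yn-3-one
Product: 12 (1RS,4R,6R,8S,11E)-4,6-bis(tert-butyldimethylsilyloxy)-1-isopropyl-4,8,12-trimethylcyclotetradec-11-en-2-yn-1-ol, via macrocyclic trimethylsilyl ether 11 (not isolated)
Conditions: TBAT (15 mol %), THF, 0.003 M (syringe pump), rt; then K2CO3 (cat.), MeOH
Reagents that add atoms: none
Why: Proposed new method: fluoride starts an autocatalytic transfer of the alkynyl group from silicon to the C1 ketone, and the resulting C1 alkoxide takes the silyl group from the next alkynylsilane, so the closure of the C1–C2 bond is trapped irreversibly as the silyl ether 11 and no free alkoxide accumulates to enolise the ketone; the closest known reactions are fluoride- or alkoxide-catalysed additions of alkynyltrimethylsilanes to enolisable ketones and Favorskii alkynylation, here run intramolecularly at high dilution, and C1 forms as a roughly 1:1 epimer mixture that is corrected in step 10.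

Step 8
Reactants: 12 (1RS,4R,6R,8S,11E)-4,6-bis(tert-butyldimethylsilyloxy)-1-isopropyl-4,8,12-trimethylcyclotetradec-11-en-2-yn-1-ol
Product: 13 (1RS,2E,4R,6R,8S,11E)-4,6-bis(tert-butyldimethylsilyloxy)-1-isopropyl-4,8,12-trimethylcyclotetradeca-2,11-dien-1-ol
Conditions: Red-Al, THF, 0 °C to rt; Rochelle salt work-up
Reagents that add atoms: none
Why: Hydroxyl-directed trans-hydroalumination of the propargylic alcohol and protonolysis give only the 2E olefin; the temperature is kept low so that the vinylalanate does not eliminate the C4 silyloxy group to an allene.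

Step 9
Reactants: 13 (1RS,2E,4R,6R,8S,11E)-4,6-bis(tert-butyldimethylsilyloxy)-1-isopropyl-4,8,12-trimethylcyclotetradeca-2,11-dien-1-ol
Product: 14 (1RS,2E,4R,6R,8S,11R,12R)-4,6-bis(tert-butyldimethylsilyloxy)-11,12-epoxy-1-isopropyl-4,8,12-trimethylcyclotetradec-2-en-1-ol
Conditions: D-fructose-derived Shi ketone (30 mol %), Oxone, K2CO3, Bu4NHSO4, MeCN/DMM/aq buffer (pH 10.5), 0 °C
Reagents that add atoms: potassium peroxymonosulfate, [K+].[O-]S(=O)(=O)OO
Why: Shi asymmetric epoxidation, in which the chiral dioxirane attacks the only electron-rich accessible olefin (trisubstituted C11=C12; the C2=C3 olefin is flanked by two quaternary carbons) through the spiro transition state and sets 11R,12R by reagent control.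

Step 10
Reactants: 14 (1RS,2E,4R,6R,8S,11R,12R)-4,6-bis(tert-butyldimethylsilyloxy)-11,12-epoxy-1-isopropyl-4,8,12-trimethylcyclotetradec-2-en-1-ol
Product: 15 (1S,2E,4R,6R,8S,11R,12S)-4,6-bis(tert-butyldimethylsilyloxy)-1,12-epoxy-1-isopropyl-4,8,12-trimethylcyclotetradec-2-en-11-ol
Conditions: Re2O7 (5 mol %), CH2Cl2, 0 °C to rt
Reagents that add atoms: none
Why: Proposed new method: the acidic rhenium oxide activates the epoxide for transannular 5-exo attack of the C1 hydroxyl at the tertiary C12 with inversion (the serratol epoxide to incensole type of closure), which only the 1S epimer can do because only it reaches the rear of C12 in a cis-bridged geometry, while the 1R epimer is converted into its perrhenate ester and re-equilibrated through the C1–C3 allyl cation ion pair (Curtin–Hammett funnelling, C4 is silylated and cannot ionise this way), so C1 (S), C12 (S) and C11 (R) are set together; the closest known reactions are Re2O7-mediated allylic alcohol transposition–epoxide opening cyclisations and acid-catalysed closure of bishomoallylic epoxy alcohols to oxolanes.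

Step 11
Reactants: 15 (1S,2E,4R,6R,8S,11R,12S)-4,6-bis(tert-butyldimethylsilyloxy)-1,12-epoxy-1-isopropyl-4,8,12-trimethylcyclotetradec-2-en-11-ol
Product: 16 (1S,2E,4R,6R,8S,11R,12S)-4,6-bis(tert-butyldimethylsilyloxy)-1,12-epoxy-1-isopropyl-4,8,12-trimethylcyclotetradec-2-en-11-yl acetate
Conditions: Ac2O, DMAP (cat.), pyridine, rt
Reagents that add atoms: acetic anhydride, CC(=O)OC(C)=O
Why: DMAP-catalysed acylation of the only free hydroxyl (secondary, C11) with retention.

Step 12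
Reactants: 16 (1S,2E,4R,6R,8S,11R,12S)-4,6-bis(tert-butyldimethylsilyloxy)-1,12-epoxy-1-isopropyl-4,8,12-trimethylcyclotetradec-2-en-11-yl acetate
Product: 17 (1S,2E,4R,6R,8S,11R,12S)-1,12-epoxy-4,6-dihydroxy-1-isopropyl-4,8,12-trimethylcyclotetradec-2-en-11-yl acetate
Conditions: HF·pyridine, pyridine, THF, 0 °C to rt
Reagents that add atoms: none
Why: Buffered fluoride desilylation removes both silyl ethers while the acetate, the allylic ether and the tertiary allylic alcohol are left intact.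

Step 13
Reactants: 17 (1S,2E,4R,6R,8S,11R,12S)-1,12-epoxy-4,6-dihydroxy-1-isopropyl-4,8,12-trimethylcyclotetradec-2-en-11-yl acetate
Product: 18 (1S,2E,4R,8S,11R,12S)-1,12-epoxy-4-hydroxy-1-isopropyl-4,8,12-trimethyl-6-oxocyclotetradec-2-en-11-yl acetate
Conditions: Dess–Martin periodinane, pyridine, CH2Cl2, 0 °C to rt
Reagents that add atoms: none
Why: Dess–Martin oxidation of the secondary C6 alcohol (the tertiary C4 hydroxyl is inert) under buffered non-basic conditions avoids retro-aldol or dehydration of the β-hydroxy ketone and removes the auxiliary C6 centre.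

**Compound list**

1 | (S)-citronellal, (3S)-3,7-dimethyloct-6-enal | O=CC[C@@H](C)CCC=C(C)C | starting material
2 | 4-(trimethylsilyl)but-3-yn-2-one | CC(=O)C#C[Si](C)(C)C | starting material
3 | (5R,7S)-5-hydroxy-7,11-dimethyl-1-(trimethylsilyl)dodec-10-en-1-yn-3-one | C[Si](C)(C)C#CC(=O)C[C@H](O)C[C@@H](C)CCC=C(C)C | intermediate
4 | (3R,5R,7S)-3,7,11-trimethyl-1-(trimethylsilyl)dodec-10-en-1-yne-3,5-diol | C[Si](C)(C)C#C[C@](C)(O)C[C@H](O)C[C@@H](C)CCC=C(C)C | intermediate
5 | (3R,5R,7S)-3,5-bis(tert-butyldimethylsilyloxy)-3,7,11-trimethyl-1-(trimethylsilyl)dodec-10-en-1-yne | C[Si](C)(C)C#C[C@](C)(O[Si](C)(C)C(C)(C)C)C[C@H](O[Si](C)(C)C(C)(C)C)C[C@@H](C)CCC=C(C)C | intermediate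
6 | (2E,6S,8R,10R)-8,10-bis(tert-butyldimethylsilyloxy)-2,6,10-trimethyl-12-(trimethylsilyl)dodec-2-en-11-yn-1-ol | C[Si](C)(C)C#C[C@](C)(O[Si](C)(C)C(C)(C)C)C[C@H](O[Si](C)(C)C(C)(C)C)C[C@@H](C)CC/C=C(\C)CO | intermediate
7 | (2E,6S,8R,10R)-1-bromo-8,10-bis(tert-butyldimethylsilyloxy)-2,6,10-trimethyl-12-(trimethylsilyl)dodec-2-en-11-yne | C[Si](C)(C)C#C[C@](C)(O[Si](C)(C)C(C)(C)C)C[C@H](O[Si](C)(C)C(C)(C)C)C[C@@H](C)CC/C=C(\C)CBr | intermediate
8 | 3-methylbutan-2-one | CC(=O)C(C)C | starting material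
9 | lithium 3-methylbut-1-en-2-olate (not isolated) | [Li+].[O-]C(=C)C(C)C | intermediate
10 | (6E,10S,12R,14R)-12,14-bis(tert-butyldimethylsilyloxy)-2,6,10,14-tetramethyl-16-(trimethylsilyl)hexadec-6-en-15-yn-3-one | C[Si](C)(C)C#C[C@](C)(O[Si](C)(C)C(C)(C)C)C[C@H](O[Si](C)(C)C(C)(C)C)C[C@@H](C)CC/C=C(\C)CCC(=O)C(C)C | intermediate
11 | (1RS,4R,6R,8S,11E)-4,6-bis(tert-butyldimethylsilyloxy)-1-isopropyl-4,8,12-trimethyl-1-(trimethylsilyloxy)cyclotetradec-11-en-2-yne (not isolated, both C1 epimers) | CC(C)C1(O[Si](C)(C)C)C#C[C@](C)(O[Si](C)(C)C(C)(C)C)C[C@H](O[Si](C)(C)C(C)(C)C)C[C@@H](C)CC/C=C(\C)CC1 | intermediate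
12 | (1RS,4R,6R,8S,11E)-4,6-bis(tert-butyldimethylsilyloxy)-1-isopropyl-4,8,12-trimethylcyclotetradec-11-en-2-yn-1-ol (both C1 epimers) | CC(C)C1(O)C#C[C@](C)(O[Si](C)(C)C(C)(C)C)C[C@H](O[Si](C)(C)C(C)(C)C)C[C@@H](C)CC/C=C(\C)CC1 | intermediate
13 | (1RS,2E,4R,6R,8S,11E)-4,6-bis(tert-butyldimethylsilyloxy)-1-isopropyl-4,8,12-trimethylcyclotetradeca-2,11-dien-1-ol (both C1 epimers) | CC(C)C1(O)/C=C/[C@](C)(O[Si](C)(C)C(C)(C)C)C[C@H](O[Si](C)(C)C(C)(C)C)C[C@@H](C)CC/C=C(\C)CC1 | intermediate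
14 | (1RS,2E,4R,6R,8S,11R,12R)-4,6-bis(tert-butyldimethylsilyloxy)-11,12-epoxy-1-isopropyl-4,8,12-trimethylcyclotetradec-2-en-1-ol (both C1 epimers) | CC(C)C1(O)/C=C/[C@](C)(O[Si](C)(C)C(C)(C)C)C[C@H](O[Si](C)(C)C(C)(C)C)C[C@@H](C)CC[C@H]2O[C@]2(C)CC1 | intermediate
15 | (1S,2E,4R,6R,8S,11R,12S)-4,6-bis(tert-butyldimethylsilyloxy)-1,12-epoxy-1-isopropyl-4,8,12-trimethylcyclotetradec-2-en-11-ol | O[C@@H]1CC[C@H](C)C[C@@H](O[Si](C)(C)C(C)(C)C)C[C@@](C)(O[Si](C)(C)C(C)(C)C)/C=C/[C@@]2(C(C)C)CC[C@]1(C)O2 | intermediate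
16 | (1S,2E,4R,6R,8S,11R,12S)-4,6-bis(tert-butyldimethylsilyloxy)-1,12-epoxy-1-isopropyl-4,8,12-trimethylcyclotetradec-2-en-11-yl acetate | CC(=O)O[C@@H]1CC[C@H](C)C[C@@H](O[Si](C)(C)C(C)(C)C)C[C@@](C)(O[Si](C)(C)C(C)(C)C)/C=C/[C@@]2(C(C)C)CC[C@]1(C)O2 | intermediate
17 | (1S,2E,4R,6R,8S,11R,12S)-1,12-epoxy-4,6-dihydroxy-1-isopropyl-4,8,12-trimethylcyclotetradec-2-en-11-yl acetate | CC(=O)O[C@@H]1CC[C@H](C)C[C@@H](O)C[C@@](C)(O)/C=C/[C@@]2(C(C)C)CC[C@]1(C)O2 | intermediate
18 | (1S,2E,4R,8S,11R,12S)-1,12-epoxy-4-hydroxy-1-isopropyl-4,8,12-trimethyl-6-oxocyclotetradec-2-en-11-yl acetate (CNP0131678.1) | CC(=O)O[C@@H]1CC[C@H](C)CC(=O)C[C@@](C)(O)/C=C/[C@@]2(C(C)C)CC[C@]1(C)O2 | target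

**Step count**

Total steps: 13. Longest linear sequence: 13 steps, from (S)-citronellal 1.

**Steps most likely to fail and fallbacks**

Step 7 (macrocyclisation by alkynyl transfer to an enolisable ketone). The fallback sets out from 10 and comes back at 12, closing the ring at the alkyne instead. Prop-1-ynylmagnesium bromide is added to the ketone of 10 to give the propynyl carbinol (3RS,6E,10S,12R,14R)-12,14-bis(tert-butyldimethylsilyloxy)-2,6,10,14-tetramethyl-3-(prop-1-yn-1-yl)-16-(trimethylsilyl)hexadec-6-en-15-yn-3-ol F1. K2CO3 in MeOH removes the C-silyl group to give the terminal alkyne (3RS,6E,10S,12R,14R)-12,14-bis(tert-butyldimethylsilyloxy)-2,6,10,14-tetramethyl-3-(prop-1-yn-1-yl)hexadec-6-en-15-yn-3-ol F2. Its dianion (n-BuLi 2.2 equiv, then MeI 1 equiv, −78 °C) is C-methylated to the bis(methylalkyne) (3RS,6E,10S,12R,14R)-12,14-bis(tert-butyldimethylsilyloxy)-2,6,10,14-tetramethyl-3-(prop-1-yn-1-yl)heptadec-6-en-15-yn-3-ol F3. Ring-closing alkyne metathesis (molybdenum alkylidyne silanolate catalyst, 5 Å MS, toluene, high dilution) then forms the C2≡C3 bond and gives 12.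

Step 8 (hydride reduction of an alkyne flanked by two quaternary carbons, with possible loss of the C4 silyloxy group to an allene). The fallback sets out from 12 and comes back at 13. Hydroxyl-directed ruthenium-catalysed trans-hydrostannation ([Cp*RuCl]4, Bu3SnH, CH2Cl2) gives the alkenylstannane (1RS,2Z,4R,6R,8S,11E)-4,6-bis(tert-butyldimethylsilyloxy)-1-isopropyl-4,8,12-trimethyl-2-(tributylstannyl)cyclotetradeca-2,11-dien-1-ol F4. Copper-mediated protodestannation (CuTC, tetrabutylammonium diphenylphosphinate, DMF) then gives 13 without any aluminium hydride.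

Step 10 (convergence of the 1R epimer may fail through elimination or capture of the allyl cation by the epoxide oxygen). The fallback sets out from 14 and comes back at 16. With CSA in wet THF the 1S epimer closes to 15 as before and goes on through step 11. The 1R epimer is hydrolysed at C12 with inversion to the triol (1R,2E,4R,6R,8S,11R,12S)-4,6-bis(tert-butyldimethylsilyloxy)-1-isopropyl-4,8,12-trimethylcyclotetradec-2-ene-1,11,12-triol F5. Its secondary C11 hydroxyl is acetylated (Ac2O, pyridine) to (1R,2E,4R,6R,8S,11R,12S)-4,6-bis(tert-butyldimethylsilyloxy)-1,12-dihydroxy-1-isopropyl-4,8,12-trimethylcyclotetradec-2-en-11-yl acetate F6. Ionisation of the tertiary allylic C1 hydroxyl (cat. Bi(OTf)3 or Re2O7, CH2Cl2) then lets the C12 hydroxyl close the oxolane from the other side (SN1, cis-bridge controlled) to give 16.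

**Further compounds**

F1 | step 7 | (3RS,6E,10S,12R,14R)-12,14-bis(tert-butyldimethylsilyloxy)-2,6,10,14-tetramethyl-3-(prop-1-yn-1-yl)-16-(trimethylsilyl)hexadec-6-en-15-yn-3-ol | C[Si](C)(C)C#C[C@](C)(O[Si](C)(C)C(C)(C)C)C[C@H](O[Si](C)(C)C(C)(C)C)C[C@@H](C)CC/C=C(\C)CCC(O)(C#CC)C(C)C
F2 | step 7 | (3RS,6E,10S,12R,14R)-12,14-bis(tert-butyldimethylsilyloxy)-2,6,10,14-tetramethyl-3-(prop-1-yn-1-yl)hexadec-6-en-15-yn-3-ol | C#C[C@](C)(O[Si](C)(C)C(C)(C)C)C[C@H](O[Si](C)(C)C(C)(C)C)C[C@@H](C)CC/C=C(\C)CCC(O)(C#CC)C(C)C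
F3 | step 7 | (3RS,6E,10S,12R,14R)-12,14-bis(tert-butyldimethylsilyloxy)-2,6,10,14-tetramethyl-3-(prop-1-yn-1-yl)heptadec-6-en-15-yn-3-ol | CC#C[C@](C)(O[Si](C)(C)C(C)(C)C)C[C@H](O[Si](C)(C)C(C)(C)C)C[C@@H](C)CC/C=C(\C)CCC(O)(C#CC)C(C)C
F4 | step 8 | (1RS,2Z,4R,6R,8S,11E)-4,6-bis(tert-butyldimethylsilyloxy)-1-isopropyl-4,8,12-trimethyl-2-(tributylstannyl)cyclotetradeca-2,11-dien-1-ol | CC(C)C1(O)/C([Sn](CCCC)(CCCC)CCCC)=C/[C@](C)(O[Si](C)(C)C(C)(C)C)C[C@H](O[Si](C)(C)C(C)(C)C)C[C@@H](C)CC/C=C(\C)CC1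
F5 | step 10 | (1R,2E,4R,6R,8S,11R,12S)-4,6-bis(tert-butyldimethylsilyloxy)-1-isopropyl-4,8,12-trimethylcyclotetradec-2-ene-1,11,12-triol | CC(C)[C@@]1(O)/C=C/[C@](C)(O[Si](C)(C)C(C)(C)C)C[C@H](O[Si](C)(C)C(C)(C)C)C[C@@H](C)CC[C@@H](O)[C@@](C)(O)CC1
F6 | step 10 | (1R,2E,4R,6R,8S,11R,12S)-4,6-bis(tert-butyldimethylsilyloxy)-1,12-dihydroxy-1-isopropyl-4,8,12-trimethylcyclotetradec-2-en-11-yl acetate | CC(C)[C@@]1(O)/C=C/[C@](C)(O[Si](C)(C)C(C)(C)C)C[C@H](O[Si](C)(C)C(C)(C)C)C[C@@H](C)CC[C@@H](OC(C)=O)[C@@](C)(O)CC1
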